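## Structural features

The target is an achiral depside, 2-heptyl-4-[(2-hydroxy-4-methoxy-6-pentylbenzoyl)oxy]-6-methoxybenzoic acid. Its two benzene rings are joined only by an aryl ester between the carboxyl carbon of ring A and the C4 oxygen of ring B. Ring A is a 2-hydroxy-4-methoxy-6-pentylbenzoyl unit. Ring B is a benzoic acid with the carboxyl group at C1, methoxy at C2, the acyloxy group at C4 and heptyl at C6, so both carbonyl carbons sit between two ortho substituents. There is no stereocentre and no stereogenic double bond, so no stereocentres are adjacent and the problem is purely regiochemical. The fragile groups are the depside link, an activated phenyl ester that alkoxide, hydroxide or amines cleave or transfer, and the electron-rich, doubly ortho-substituted ring-B acid, which cannot be released from a simple alkyl ester by saponification without destroying the depside. The real difficulty is ring B: its two meta-related oxygens must be distinguished against the normal bias of a resorcylate, with the hydrogen-bonded ortho oxygen methylated and the more reactive para oxygen free for acylation. The acylation itself then has to use a di-ortho-substituted acyl donor. The key step exploits the contiguous ring-B segment C6(heptyl)–C1(carboxyl)–C2(OMe)–C3(H), which is the C6–C5–C4–C3 diene of a 4-methoxy-2-pyrone-5-carboxylate; only C4 with its oxygen and C5 are added, as a ketene acetal whose oxygen arrives unmethylated.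

## Logic of the disconnections

**20 to 19.** The O–CH2 bonds of a benzyl ester on ring B and a benzyl ether on the ortho oxygen of ring A are restored. The acid and the ortho phenol must be masked during ester formation and released without base, nucleophile or strong acid, because the depside ester tolerates none of them. All reactive groups of 19 are thereby capped and one operation unmasks both. The forward step, hydrogenolysis, must leave the aryl ester and both arenes alone; no other reducible group is present.

**19 to 12 and 17 (through 18).** The depside C(=O)–O(aryl) bond is cut. It is the only bond between the rings, so the molecule falls into two monocyclic pieces of similar size and the route becomes convergent. The forward step needs a strongly activated acyl donor, 18, because the acyl carbon is flanked by pentyl and benzyloxy. It also needs 12 to have exactly one free hydroxyl.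

**12 to 6 and 8 (key disconnection).** The ring-B bonds C3–C4 and C5–C6 are cut. This removes a two-carbon unit that carries the only free oxygen and leaves heptyl, ester and methyl ether on a four-carbon diene inside 6. The regiochemical problem of ring B is thus moved into a heterocycle in which every substituent is placed by construction. The forward step demands that 6 behave as an electron-poor diene despite its methoxy group, that the CH2 of 8 bond to pyrone C6 and not elsewhere, and that carbon dioxide and silanol be lost afterwards.

**6 to 5, then 5 to 2 and 3 (through 4), then 2 to 1.** First the O–CH3 bond at C4 is cut. Then the lactone O1–C2 bond and the bond from pyrone C5 to the octanoyl carbon are cut. 5 is the enol lactone of a 2-acyl-3-oxoglutarate, so the symmetrical diester 2 and acid chloride 3 supply every carbon. The forward steps require C-acylation and not O-acylation, monoacylation, lactonisation through the enol oxygen of the new ketone onto the remote ester, and methylation on the C4 oxygen and not the carbonyl oxygen. The ester exchange from 1 is placed first because the benzyl ester is carried unchanged as far as 19.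

**8 to 7.** One O–Si bond is cut, which is an enolate silylation in the forward sense. The reagent must be silylated on oxygen and handled dry.

**17 to 16, 15, 14 and 13.** In turn, the carboxyl group is taken back to the aldehyde, the O–benzyl and O–methyl bonds are cut, and finally the aryl–CHO bond is cut. 13 already holds the pentyl chain and both oxygens. A formyl group between pentyl and hydroxyl chelates the neighbouring hydroxyl and so differentiates the two: the free para hydroxyl is methylated first and the chelated one benzylated second. The forward steps demand formylation at the carbon between pentyl and hydroxyl, clean monomethylation, and oxidation without ring chlorination.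

## Other disconnections considered

**Alternative 1:** The cut removes both carbon substituents of ring B, the C6–heptyl bond and the C1–carboxyl bond, from an intact 1,3-dioxygenated arene.
- **Forward step:** Silyl ether A1, (3-fluoro-5-methoxyphenoxy)triisopropylsilane, would be lithiated between fluorine and methoxy and lose fluoride to give the aryne. Heptylmagnesium bromide A2 would add at the aryne carbon remote from the methoxy group, and the arylmagnesium carbon next to it would be carboxylated to give A3, 2-heptyl-6-methoxy-4-(triisopropylsilyloxy)benzoic acid. Benzylation of the carboxylate and desilylation would then lead to 12.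
- **In favour:** Two C–C bonds would form in one flask on an arene that already holds both oxygens in differentiated form. The regiochemical preference of additions to 3-alkoxyarynes is well established. About four operations reach 12 against five here (steps 1 to 5), so on step economy it is the equal of the chosen plan or slightly better. Its elementary steps are individually better precedented than the cycloaddition of 6.
- **Against:** Three ortho sites compete in the lithiation and the alkyllithium base competes with A2 for the aryne. The outcome rests on a kinetic preference and not on connectivity, so a minor regioisomer would need separating. The sequence is cryogenic and moisture-sensitive throughout.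
- **Comparison:** Both plans meet at 12. The aryne route relies on the bias of a polar addition, whereas the pyrone route writes the substitution pattern into the bonds of 6, so no regioisomer of 12 can arise from a productive cycloaddition. The chosen route is kept for that reason and because it starts from inexpensive acyclic materials, but the aryne route is a serious competitor.

**Alternative 2:** Here ring A is the ring that is made, by cutting its C1–C2 and C5–C6 bonds while the depside ester stays intact.
- **Forward step:** Ynoate A4, benzyl 2-heptyl-6-methoxy-4-(oct-2-ynoyloxy)benzoate (from 12 and the C8 ynoic acid), would react with the Brassard diene A5, 1,3-dimethoxy-1-(trimethylsilyloxy)buta-1,3-diene. The CH2 terminus of the diene would bond to the pentyl-bearing alkyne carbon. Loss of the acetal methoxy group and of silicon would give A6, benzyl 2-heptyl-4-[(2-hydroxy-4-methoxy-6-pentylbenzoyl)oxy]-6-methoxybenzoate, and hydrogenolysis of its one benzyl group would give the target.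
- **In favour:** The ring-A oxygen pattern (free ortho hydroxyl, para methyl ether) would come from the diene without any protecting group. The hindered acylation of step 10 is replaced by esterification with an unhindered acid, and steps 6 to 9 disappear. The total falls by about two steps, so on step and protecting-group economy it is better than the chosen plan.
- **Against:** It is linear, with ring A built on the most valuable intermediate. β-Alkyl ynoates are sluggish dienophiles toward this diene and would need heating that the diene tolerates poorly. The aryl ynoate is also an acylating agent, so conjugate addition of the diene followed by expulsion of the ring-B phenoxide, or closure to a pyrone, could cut the depside link.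
- **Comparison:** It does not address ring B and still needs 12, so it competes with steps 6 to 10 and not with step 5. Both plans use a [4+2]/aromatisation sequence steered by ketene-acetal polarisation and are equal in kind. The chosen plan places its uncertain cycloaddition early, on cheap material, and ends with a conventional convergent esterification.

**Alternative 3:** The cuts are the depside C–O bond and the ring-A C1–C6 bond.
- **Forward step:** Diketo-dioxinone A7, 6-(2,4-dioxononyl)-2,2-dimethyl-4H-1,3-dioxin-4-one, heated with 12 would release an acylketene. The phenol oxygen of 12 would capture it to give triketo ester A8, benzyl 2-heptyl-6-methoxy-4-[(3,5,7-trioxododecanoyl)oxy]benzoate. Aldol closure of C2 on C7 and dehydration would give resorcylate A9, benzyl 4-[(2,4-dihydroxy-6-pentylbenzoyl)oxy]-2-heptyl-6-methoxybenzoate. Selective methylation of the non-chelated para hydroxyl would give A6 and hydrogenolysis the target.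
- **In favour:** The ester bond forms by addition to a ketene, which is insensitive to the crowding that burdens step 10; on this point it is better than the chosen plan. Ring A needs no protecting group and the sequence follows biosynthetic logic.
- **Against:** An aryl 3,5-dioxo ester can lactonise through its C5 enol oxygen to a 4-hydroxy-2-pyrone and expel 12, a far better leaving group than an alkoxide, in competition with the C2–C7 aldol. Phenols are weaker ketene traps than alcohols, A7 takes several steps to make, and a late regioselective methylation is added.
- **Comparison:** Step count is about equal (A7, capture and aromatisation, methylation and hydrogenolysis against steps 6 to 11). Like alternative 2 it presupposes 12 and is compatible with the key step chosen here. The chosen plan prefers to join the rings with a stable, fully aromatic acid, 17, that already carries its methyl ether.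

Key step: step 5

Assumption: the target is taken as the achiral depside named above. The pyrone, numbered as a 2-pyrone, is benzyl 6-heptyl-4-methoxy-2-oxo-2H-pyran-5-carboxylate; this 2-pyrone numbering (O1, C2 carbonyl, C3 to C6) is used in all mechanistic discussion. The atom mapping of its C3–C6 diene and of the two ketene-acetal carbons onto ring B was checked and needs no correction.

## Route

Step 1
Reactants: 1 dimethyl 3-oxopentanedioate
Product: 2 dibenzyl 3-oxopentanedioate
Conditions: BnOH (2.2 equiv), DMAP (cat.), toluene, reflux, removal of MeOH (4 Å MS)
Reagents that add atoms: benzyl alcohol, OCc1ccccc1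
Why: Transesterification of a β-keto ester, which proceeds readily under DMAP catalysis through the enol or acylketene pathway and is driven by removal of methanol. The benzyl ester is installed here because it is carried unchanged to the last step, where hydrogenolysis releases the hindered ring-B acid.

Step 2
Reactants: 2 dibenzyl 3-oxopentanedioate; 3 octanoyl chloride
Product: 5 benzyl 2-heptyl-4-hydroxy-6-oxo-6H-pyran-3-carboxylate, via dibenzyl 2-octanoyl-3-oxopentanedioate 4 (not isolated)
Conditions: MgCl2, pyridine, CH2Cl2, 0 °C to rt; aq. HCl work-up; crude 4, DBU (1.1 equiv), toluene, 80 °C; then 1 M HCl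
Reagents that add atoms: none
Why: Soft enolisation with MgCl2 and pyridine gives the magnesium chelate of the β-keto ester, which is acylated on carbon by the acid chloride (C-acylation of a 1,3-dicarbonyl compound). The 3,5-dioxo ester 4 then lactonises through the enol oxygen of the octanoyl ketone onto the remote benzyl ester with loss of benzyl alcohol, the standard base-mediated synthesis of 4-hydroxy-2-pyrones. No other six-membered closure is possible, so the heptyl group and the retained ester end up on adjacent carbons (pyrone C6 and C5).

Step 3
Reactants: 5 benzyl 2-heptyl-4-hydroxy-6-oxo-6H-pyran-3-carboxylate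
Product: 6 benzyl 2-heptyl-4-methoxy-6-oxo-6H-pyran-3-carboxylate
Conditions: Me2SO4, K2CO3, acetone, reflux
Reagents that add atoms: dimethyl sulfate, COS(=O)(=O)OC
Why: O-Alkylation of the vinylogous acid; under carbonate in acetone, 4-hydroxy-2-pyrones are methylated on the C4 oxygen to give the 4-methoxy-2-pyrone and not the isomeric 2-methoxy-4-pyranone. The benzyl ester and the lactone are inert to these conditions.

Step 4
Reactants: 7 trimethylsilyl acetate
Product: 8 1,1-bis(trimethylsilyloxy)ethene
Conditions: LDA, THF, −78 °C; TMSCl, −78 °C to rt; pentane, filtration, distillation
Reagents that add atoms: chlorotrimethylsilane, C[Si](C)(C)Cl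
Why: Ester enolisation followed by O-silylation (silyl ketene acetal formation); the lithium enolate of the silyl ester is trapped on oxygen by the chlorosilane. The product is distilled and kept dry because it is readily hydrolysed.

Step 5
Reactants: 6 benzyl 2-heptyl-4-methoxy-6-oxo-6H-pyran-3-carboxylate; 8 1,1-bis(trimethylsilyloxy)ethene
Product: 12 benzyl 2-heptyl-4-hydroxy-6-methoxybenzoate, via bridged lactone cycloadduct 9 (not isolated), via bis(silyloxy)cyclohexadiene 10 (not isolated), via aryl trimethylsilyl ether 11 (not isolated)
Conditions: 8 (4 equiv), toluene, 120 °C, sealed tube; then 1 M HCl, THF, rt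
Reagents that add atoms: none
Why: The step is an inverse-electron-demand Diels–Alder reaction followed by cycloreversion, the ketene-acetal variant of the known conversion of 2-pyrone-5-carboxylates (coumalates and the 4,6-disubstituted isodehydroacetates) into benzoates. The nucleophilic CH2 of 8 bonds to C6 of 6, which is both the δ-position of the lactone carbonyl and the β-position of the C5 benzyl ester, and the acetal carbon bonds to C3, either in a concerted asynchronous [4+2] or by Michael addition followed by 6-(enolexo)-exo-trig closure of the dienolate carbon C3 onto the bis(silyloxy)carbenium ion; this is the only ring closed and it gives the 2-oxabicyclo[2.2.2]oct-5-en-3-one 9. Retro-[4+2] extrusion of carbon dioxide from 9 gives diene 10, whose CH2–C(OSiMe3)2 unit can aromatise in one way only, by 1,2-loss of trimethylsilanol, to aryl silyl ether 11, and dilute acid frees phenol 12. The two bridgehead stereocentres of 9 are transient, racemic and destroyed on aromatisation, so no stereocontrol is needed. The required regiochemistry (acetal carbon to C3, CH2 to C6) is secured by the push–pull polarisation of the diene: the C5 ester and the ring carbonyl make C6 the electrophilic terminus, C3 is the α-carbon of the lactone, and the C4 methoxy group lowers the electrophilicity of C4 so that conjugate addition there should not compete. A free C4 phenol beside the C2 methyl ether follows from the fact that both acetal oxygens carry silicon, so whichever is eliminated the remaining one is unmasked on work-up. The methoxy and heptyl groups make 6 a slower diene than a coumalate, which is why 8 is used in excess at 120 °C in a closed vessel.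

Step 6
Reactants: 13 olivetol (5-pentylbenzene-1,3-diol)
Product: 14 2,4-dihydroxy-6-pentylbenzaldehyde
Conditions: POCl3, DMF, 0 °C to rt; then H2O, 50 °C
Reagents that add atoms: N,N-dimethylformamide, CN(C)C=O; water, O
Why: Vilsmeier–Haack formylation; the chloroiminium ion attacks the resorcinol para to one hydroxyl and ortho to the other, at the carbon next to the pentyl chain, as is usual for 5-alkylresorcinols. Aqueous hydrolysis of the iminium salt gives the aldehyde.

Step 7
Reactants: 14 2,4-dihydroxy-6-pentylbenzaldehyde
Product: 15 2-hydroxy-4-methoxy-6-pentylbenzaldehyde
Conditions: MeI (1.05 equiv), K2CO3 (1.0 equiv), acetone, rt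
Reagents that add atoms: iodomethane, CI
Why: Williamson ether synthesis with chelation-based selectivity: the ortho hydroxyl is hydrogen-bonded to the formyl group and less nucleophilic, so one equivalent of base and alkylating agent should methylate the para hydroxyl.

Step 8
Reactants: 15 2-hydroxy-4-methoxy-6-pentylbenzaldehyde
Product: 16 2-(benzyloxy)-4-methoxy-6-pentylbenzaldehyde
Conditions: BnBr, K2CO3, DMF, 60 °C
Reagents that add atoms: benzyl bromide, BrCc1ccccc1
Why: Williamson benzylation of the remaining chelated phenol, which reacts in DMF on warming. The benzyl ether prevents self-acylation in step 10 and is removed together with the benzyl ester in step 11.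

Step 9
Reactants: 16 2-(benzyloxy)-4-methoxy-6-pentylbenzaldehyde
Product: 17 2-(benzyloxy)-4-methoxy-6-pentylbenzoic acid
Conditions: NaClO2, NaH2PO4, 2-methyl-2-butene, t-BuOH/H2O, rt
Reagents that add atoms: sodium chlorite, [Na+].[O-]Cl=O
Why: Pinnick oxidation, which tolerates hindered aryl aldehydes and benzyl ethers. The alkene scavenger removes hypochlorous acid before it can chlorinate the electron-rich ring.

Step 10
Reactants: 17 2-(benzyloxy)-4-methoxy-6-pentylbenzoic acid; 12 benzyl 2-heptyl-4-hydroxy-6-methoxybenzoate
Product: 19 benzyl 4-{[2-(benzyloxy)-4-methoxy-6-pentylbenzoyl]oxy}-2-heptyl-6-methoxybenzoate, via 2-(benzyloxy)-4-methoxy-6-pentylbenzoyl chloride 18 (not isolated)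
Conditions: (COCl)2, DMF (cat.), CH2Cl2, 0 °C to rt, evaporate; 12, Et3N, DMAP (cat.), CH2Cl2, 0 °C to rt
Reagents that add atoms: none
Why: Acid chloride formation followed by DMAP-catalysed acylation of a phenol; the acylpyridinium intermediate overcomes the crowding of the di-ortho-substituted acyl group. 12 has a single, unhindered hydroxyl and 18 has no α-hydrogen, so neither regiochemical nor ketene side paths are open.

Step 11
Reactants: 19 benzyl 4-{[2-(benzyloxy)-4-methoxy-6-pentylbenzoyl]oxy}-2-heptyl-6-methoxybenzoate
Product: 20 2-heptyl-4-[(2-hydroxy-4-methoxy-6-pentylbenzoyl)oxy]-6-methoxybenzoic acid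
Conditions: H2 (1 atm), Pd/C (10%), EtOAc, rt
Reagents that add atoms: none
Why: Catalytic hydrogenolysis cleaves the benzyl ester and the benzyl ether at their O–CH2 bonds under neutral conditions. The depside aryl ester, the methyl ethers and the arenes are not reduced, so the acid and the phenol are released without any nucleophile or base that could break the depside link.

## Compound list

1 | dimethyl 3-oxopentanedioate | COC(=O)CC(=O)CC(=O)OC | starting material
2 | dibenzyl 3-oxopentanedioate | O=C(CC(=O)OCc1ccccc1)CC(=O)OCc1ccccc1 | intermediate
3 | octanoyl chloride | CCCCCCCC(Cl)=O | starting material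
4 | dibenzyl 2-octanoyl-3-oxopentanedioate (enolised, configurationally labile centre, racemic) | CCCCCCCC(=O)C(C(=O)OCc1ccccc1)C(=O)CC(=O)OCc1ccccc1 | intermediate (not isolated)
5 | benzyl 2-heptyl-4-hydroxy-6-oxo-6H-pyran-3-carboxylate | CCCCCCCC1=C(C(=O)OCc2ccccc2)C(O)=CC(=O)O1 | intermediate
6 | benzyl 2-heptyl-4-methoxy-6-oxo-6H-pyran-3-carboxylate | CCCCCCCC1=C(C(=O)OCc2ccccc2)C(OC)=CC(=O)O1 | intermediate
7 | trimethylsilyl acetate | CC(=O)O[Si](C)(C)C | starting material
8 | 1,1-bis(trimethylsilyloxy)ethene | C=C(O[Si](C)(C)C)O[Si](C)(C)C | intermediate
9 | benzyl 1-heptyl-5-methoxy-3-oxo-8,8-bis(trimethylsilyloxy)-2-oxabicyclo[2.2.2]oct-5-ene-6-carboxylate (racemic, one enantiomer drawn; the two bridgehead configurations are mutually fixed by the bicycle) | CCCCCCC[C@@]12CC(O[Si](C)(C)C)(O[Si](C)(C)C)[C@@H](C(=O)O1)C(OC)=C2C(=O)OCc1ccccc1 | intermediate (not isolated)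
10 | benzyl 2-heptyl-6-methoxy-4,4-bis(trimethylsilyloxy)cyclohexa-1,5-diene-1-carboxylate | CCCCCCCC1=C(C(=O)OCc2ccccc2)C(OC)=CC(O[Si](C)(C)C)(O[Si](C)(C)C)C1 | intermediate (not isolated)
11 | benzyl 2-heptyl-6-methoxy-4-(trimethylsilyloxy)benzoate | CCCCCCCc1cc(O[Si](C)(C)C)cc(OC)c1C(=O)OCc1ccccc1 | intermediate (not isolated)
12 | benzyl 2-heptyl-4-hydroxy-6-methoxybenzoate | CCCCCCCc1cc(O)cc(OC)c1C(=O)OCc1ccccc1 | intermediate
13 | olivetol (5-pentylbenzene-1,3-diol) | CCCCCc1cc(O)cc(O)c1 | starting material
14 | 2,4-dihydroxy-6-pentylbenzaldehyde | CCCCCc1cc(O)cc(O)c1C=O | intermediate
15 | 2-hydroxy-4-methoxy-6-pentylbenzaldehyde | CCCCCc1cc(OC)cc(O)c1C=O | intermediate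
16 | 2-(benzyloxy)-4-methoxy-6-pentylbenzaldehyde | CCCCCc1cc(OC)cc(OCc2ccccc2)c1C=O | intermediate
17 | 2-(benzyloxy)-4-methoxy-6-pentylbenzoic acid | CCCCCc1cc(OC)cc(OCc2ccccc2)c1C(=O)O | intermediate
18 | 2-(benzyloxy)-4-methoxy-6-pentylbenzoyl chloride | CCCCCc1cc(OC)cc(OCc2ccccc2)c1C(=O)Cl | intermediate (not isolated)
19 | benzyl 4-{[2-(benzyloxy)-4-methoxy-6-pentylbenzoyl]oxy}-2-heptyl-6-methoxybenzoate | CCCCCCCc1cc(OC(=O)c2c(OCc3ccccc3)cc(OC)cc2CCCCC)cc(OC)c1C(=O)OCc1ccccc1 | intermediate
20 | 2-heptyl-4-[(2-hydroxy-4-methoxy-6-pentylbenzoyl)oxy]-6-methoxybenzoic acid | CCCCCCCc1cc(OC(=O)c2c(O)cc(OC)cc2CCCCC)cc(OC)c1C(=O)O | target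

## Step count and least certain steps

Total: 11 steps. Longest linear sequence: 6 steps (1 to 2, 5, 6, 12, 19, 20 by steps 1, 2, 3, 5, 10, 11; equally 13 to 20 by steps 6 to 11).

**Step 5 (key step).** The most likely failure is insufficient cycloaddition reactivity. The C4 methoxy group makes the diene less electron-poor and the heptyl group crowds the C6 terminus, so thermal O-to-C silyl migration and adventitious hydrolysis may consume 8 before it adds. A second failure mode is conjugate addition at C6 followed by opening of the lactone instead of closure at C3. The fallback sets out from 3 and returns at 12. Commercially available 4-methoxy-6-methyl-2H-pyran-2-one is deprotonated at its C6 methyl group (LDA, THF, −78 °C, two equivalents of the anion) and acylated with 3 to give 4-methoxy-6-(2-oxononyl)-2H-pyran-2-one F1. Sodium benzyloxide (NaOCH2Ph) in benzyl alcohol/THF then opens the lactone to the open-chain benzyl ester. Its dienolate attacks the heptyl ketone through the former pyrone C3 (aldol), and dehydration should give 12 directly, with the methyl ether ortho and the free hydroxyl para to the ester. This replaces the cycloaddition by an alkoxide-triggered pyrone-to-resorcylate recyclisation.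

**Step 2.** Competing O-acylation or double acylation may occur in the magnesium-mediated step. With benzyl esters the lactonisation may be sluggish or give way to retro-Claisen loss of the octanoyl group, because the strongly acidic cyclisation media that serve for methyl esters cannot be used. The fallback sets out from 3 and returns at 5. 3 acylates Meldrum's acid (pyridine, CH2Cl2, 0 °C) to 5-(1-hydroxyoctylidene)-2,2-dimethyl-1,3-dioxane-4,6-dione F2. Heating F2 with benzyl alcohol in toluene gives benzyl 3-oxodecanoate F3. F3 is condensed with malonyl dichloride, by C-acylation at the active methylene and ring closure through the ketone enol oxygen, to give 5. This forms the C4–C5 and O1–C2 bonds of the pyrone instead and needs neither 1 nor 2.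

**Step 10.** Acylation by the di-ortho-substituted acid chloride may be slow. The ortho benzyl ether of 18 may also be lost under the hydrogen chloride of its formation (acylium-assisted debenzylation), leading to self-condensation. The fallback sets out from 17 and returns at 20. Hydrogenolysis of 17 (H2, Pd/C, EtOAc) gives 2-hydroxy-4-methoxy-6-pentylbenzoic acid F4. F4 and 12 are condensed with trifluoroacetic anhydride in toluene at rt through the mixed anhydride, the hydrogen-bonded ortho hydroxyl remaining free, to give benzyl 2-heptyl-4-[(2-hydroxy-4-methoxy-6-pentylbenzoyl)oxy]-6-methoxybenzoate F5. Hydrogenolysis of its single benzyl ester gives 20.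

**Step 7.** Discrimination between the two hydroxyls may be poor, giving over-methylation to the dimethyl ether or incomplete conversion, because the selectivity rests only on the hydrogen bond to the formyl group. The fallback sets out from 14 and returns at 15. Exhaustive methylation (excess MeI, K2CO3, DMF) gives 2,4-dimethoxy-6-pentylbenzaldehyde F6. Chelation-controlled cleavage of only the methyl ether ortho to the formyl group with BCl3 in CH2Cl2 at −78 to 0 °C then gives 15.

## Further compounds

F1 | step 5 | 4-methoxy-6-(2-oxononyl)-2H-pyran-2-one | CCCCCCCC(=O)CC1=CC(OC)=CC(=O)O1
F2 | step 2 | 5-(1-hydroxyoctylidene)-2,2-dimethyl-1,3-dioxane-4,6-dione | CCCCCCCC(O)=C1C(=O)OC(C)(C)OC1=O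
F3 | step 2 | benzyl 3-oxodecanoate | CCCCCCCC(=O)CC(=O)OCc1ccccc1
F4 | step 10 | 2-hydroxy-4-methoxy-6-pentylbenzoic acid | CCCCCc1cc(OC)cc(O)c1C(=O)O
F5 | step 10 | benzyl 2-heptyl-4-[(2-hydroxy-4-methoxy-6-pentylbenzoyl)oxy]-6-methoxybenzoate | CCCCCc1cc(OC)cc(O)c1C(=O)Oc1cc(CCCCCCC)c(C(=O)OCc2ccccc2)c(OC)c1
F6 | step 7 | 2,4-dimethoxy-6-pentylbenzaldehyde | CCCCCc1cc(OC)cc(OC)c1C=O
A1 | alternative 1 | (3-fluoro-5-methoxyphenoxy)triisopropylsilane | COc1cc(F)cc(O[Si](C(C)C)(C(C)C)C(C)C)c1
A2 | alternative 1 | heptylmagnesium bromide | CCCCCCC[Mg]Br
A3 | alternative 1 | 2-heptyl-6-methoxy-4-(triisopropylsilyloxy)benzoic acid | CCCCCCCc1cc(O[Si](C(C)C)(C(C)C)C(C)C)cc(OC)c1C(=O)O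
A4 | alternative 2 | benzyl 2-heptyl-6-methoxy-4-(oct-2-ynoyloxy)benzoate | CCCCCC#CC(=O)Oc1cc(CCCCCCC)c(C(=O)OCc2ccccc2)c(OC)c1
A5 | alternative 2 | 1,3-dimethoxy-1-(trimethylsilyloxy)buta-1,3-diene (geometry of the ketene-acetal double bond left open, it is lost on aromatisation) | C=C(OC)C=C(OC)O[Si](C)(C)C
A6 | alternative 2 | benzyl 2-heptyl-4-[(2-hydroxy-4-methoxy-6-pentylbenzoyl)oxy]-6-methoxybenzoate | CCCCCc1cc(OC)cc(O)c1C(=O)Oc1cc(CCCCCCC)c(C(=O)OCc2ccccc2)c(OC)c1
A7 | alternative 3 | 6-(2,4-dioxononyl)-2,2-dimethyl-4H-1,3-dioxin-4-one | CCCCCC(=O)CC(=O)CC1=CC(=O)OC(C)(C)O1
A8 | alternative 3 | benzyl 2-heptyl-6-methoxy-4-[(3,5,7-trioxododecanoyl)oxy]benzoate | CCCCCC(=O)CC(=O)CC(=O)CC(=O)Oc1cc(CCCCCCC)c(C(=O)OCc2ccccc2)c(OC)c1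
A9 | alternative 3 | benzyl 4-[(2,4-dihydroxy-6-pentylbenzoyl)oxy]-2-heptyl-6-methoxybenzoate | CCCCCc1cc(O)cc(O)c1C(=O)Oc1cc(CCCCCCC)c(C(=O)OCc2ccccc2)c(OC)c1
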